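The cyclohexenone ring (C3a, C4–C7, C7a; 2-benzofuran-1,4-dione numbering) is read as a masked 2-pyrone. C7a, which bears both the hydroxyl and the lactone carbonyl C1, is C6 of a 2-oxo-2H-pyran-6-carboxylate, its hydroxyl oxygen is the pyrone ring oxygen, and the enone α-carbon C5 is pyrone C3. The γ-lactone (C1–O2–C3) serves as an ester tether to an (E)-enol ether that carries a chiral 1-arylethyl group. One intramolecular inverse-demand Diels–Alder reaction joins C3a to C7a and C4 to C5, closing carbocycle and lactone and setting both quaternary centres. Ether cleavage, oxidation and hydrolytic loss of the bridging carbonyl as CO2 then unveil the hydroxy enone.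

Key step: step 10

Assumptions and remarks on the chemistry:
- 3-Ethynylfuran (9), 2-oxo-2H-pyran-6-carboxylic acid (15) and (S)-1-(2,4,6-triisopropylphenyl)ethanol (1) are taken as purchasable.
- The target SMILES is read as (3aR,7aR), with the CH2O arm on C3a and the 7a-hydroxyl cis, i.e. a trans-fused γ-lactone.
- The sense of induction by the (S)-auxiliary is taken from the conformational model given in step 10.
- Adducts 17–19 are numbered as 2-oxabicyclo[2.2.2]oct-5-en-3-ones: C1 = former pyrone C6 (bridgehead bearing the γ-lactone carbonyl), C4 = former pyrone C3 (bridgehead H), C5=C6 = alkene bridge, C7 = former enol-ether CH, C8 = quaternary carbon bearing the chain and the lactone CH2.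

Step 1
Reactants: 1 (S)-1-(2,4,6-triisopropylphenyl)ethanol; 2 methyl propiolate
Product: 3 methyl (E)-3-[(1S)-1-(2,4,6-triisopropylphenyl)ethoxy]prop-2-enoate
Conditions: PMe3 (10 mol %), CH2Cl2, 0 → 25 °C
Reagents that add atoms: none
Why: Phosphine-catalysed oxa-Michael addition of the secondary alcohol to the propiolate should give the β-alkoxyacrylate as its E isomer, the carbinol stereocentre being untouched.

Step 2
Reactants: 3 methyl (E)-3-[(1S)-1-(2,4,6-triisopropylphenyl)ethoxy]prop-2-enoate
Product: 5 methyl (Z)-2-iodo-3-[(1S)-1-(2,4,6-triisopropylphenyl)ethoxy]prop-2-enoate, via iodoacetate adduct 4 (not isolated)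
Conditions: NIS, AcOH, CH2Cl2, 25 °C; then Et3N, 0 → 25 °C
Reagents that add atoms: N-iodosuccinimide, O=C1CCC(=O)N1I
Why: Iodo-acetoxylation of the enol ether followed by E1cB loss of acetic acid (α-iodination of a β-alkoxyacrylate) should give the isomer with iodine cis to the alkoxy group, the alkoxy group staying trans to the ester.

Step 3
Reactants: 5 methyl (Z)-2-iodo-3-[(1S)-1-(2,4,6-triisopropylphenyl)ethoxy]prop-2-enoate
Product: 6 (Z)-2-iodo-3-[(1S)-1-(2,4,6-triisopropylphenyl)ethoxy]prop-2-en-1-ol
Conditions: DIBAL-H (2.2 equiv), CH2Cl2, −78 °C; Rochelle salt work-up; Et3N-deactivated silica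
Reagents that add atoms: none
Why: DIBAL-H 1,2-reduction of the vinylogous carbonate ester at low temperature should stop at the allylic alcohol and leave the vinyl iodide, the enol ether geometry and the benzylic ether intact.

Step 4
Reactants: 7 3-acetyldihydrofuran-2(3H)-one
Product: 8 (Z)-1-(2-oxodihydrofuran-3(2H)-ylidene)ethyl trifluoromethanesulfonate
Conditions: LiOTf, Et3N, Tf2O, CH2Cl2, 0 °C
Reagents that add atoms: triflic anhydride, O=S(=O)(OS(=O)(=O)C(F)(F)F)C(F)(F)F
Why: O-Triflation of the lithium-chelated enolate of the β-keto lactone (enol triflate formation) should place the triflate cis to the lactone carbonyl, the geometry needed for the later ring closure.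

Step 5
Reactants: 8 (Z)-1-(2-oxodihydrofuran-3(2H)-ylidene)ethyl trifluoromethanesulfonate; 9 3-ethynylfuran
Product: 10 (Z)-3-[4-(furan-3-yl)but-3-yn-2-ylidene]dihydrofuran-2(3H)-one
Conditions: Pd(PPh3)2Cl2 (3 mol %), CuI (5 mol %), Et3N, THF, 25 °C
Reagents that add atoms: none
Why: Sonogashira coupling of the alkenyl triflate with the terminal alkyne should proceed with retention of alkene geometry, leaving the alkyne cis to the lactone carbonyl.

Step 6
Reactants: 10 (Z)-3-[4-(furan-3-yl)but-3-yn-2-ylidene]dihydrofuran-2(3H)-one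
Product: 11 6-(furan-3-yl)-3-(2-hydroxyethyl)-4-methyl-2H-pyran-2-one
Conditions: Ph3PAuNTf2 (5 mol %), H2O (3 equiv), 1,4-dioxane, 50 °C
Reagents that add atoms: water, O
Why: π-Acid-catalysed 6-endo-dig cycloisomerisation of a (Z)-2-en-4-ynoate, in which the lactone carbonyl oxygen attacks the gold-activated alkyne at the furyl-bearing carbon and water hydrolyses the resulting 2-alkoxypyrylium at C2, should release the primary alcohol and leave the 2-pyrone.

Step 7
Reactants: 11 6-(furan-3-yl)-3-(2-hydroxyethyl)-4-methyl-2H-pyran-2-one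
Product: 12 6-(furan-3-yl)-3-(2-iodoethyl)-4-methyl-2H-pyran-2-one
Conditions: I2, PPh3, imidazole, CH2Cl2, 0 → 25 °C
Reagents that add atoms: iodine, II
Why: Appel iodination of the primary alcohol runs under near-neutral conditions that the furan and the pyrone should tolerate.

Step 8
Reactants: 12 6-(furan-3-yl)-3-(2-iodoethyl)-4-methyl-2H-pyran-2-one; 6 (Z)-2-iodo-3-[(1S)-1-(2,4,6-triisopropylphenyl)ethoxy]prop-2-en-1-ol
Product: 14 6-(furan-3-yl)-3-{(3E)-3-(hydroxymethyl)-4-[(1S)-1-(2,4,6-triisopropylphenyl)ethoxy]but-3-en-1-yl}-4-methyl-2H-pyran-2-one, via alkylzinc iodide 13 (not isolated)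
Conditions: Zn dust (TMSCl-activated), LiCl, THF, 40 °C; then 6, Pd(OAc)2 (2 mol %), SPhos (4 mol %), THF, 25 °C
Reagents that add atoms: none
Why: Zinc insertion into the primary iodide and Negishi sp3–sp2 coupling (a ligand system that tolerates a free hydroxyl) should replace the vinylic iodine with retention, so that the chain ends up cis to the alkoxy group.

Step 9
Reactants: 14 6-(furan-3-yl)-3-{(3E)-3-(hydroxymethyl)-4-[(1S)-1-(2,4,6-triisopropylphenyl)ethoxy]but-3-en-1-yl}-4-methyl-2H-pyran-2-one; 15 2-oxo-2H-pyran-6-carboxylic acid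
Product: 16 (2E)-2-{2-[6-(furan-3-yl)-4-methyl-2-oxo-2H-pyran-3-yl]ethyl}-3-[(1S)-1-(2,4,6-triisopropylphenyl)ethoxy]prop-2-en-1-yl 2-oxo-2H-pyran-6-carboxylate
Conditions: DIC, DMAP (1.5 equiv), CH2Cl2, 0 °C; kept cold and used at once
Reagents that add atoms: none
Why: Steglich esterification with the acid held as its DMAP salt should acylate the primary allylic alcohol without exposing the acid-labile enol ether to free acid.

Step 10
Reactants: 16 (2E)-2-{2-[6-(furan-3-yl)-4-methyl-2-oxo-2H-pyran-3-yl]ethyl}-3-[(1S)-1-(2,4,6-triisopropylphenyl)ethoxy]prop-2-en-1-yl 2-oxo-2H-pyran-6-carboxylate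
Product: 17 endo cycloadduct, a 2-oxabicyclo[2.2.2]oct-5-en-3-one with the γ-lactone fused across C1–C8, the chain on C8 and the (1S)-1-(2,4,6-triisopropylphenyl)ethoxy group on C7 both syn to the C5=C6 bridge
Conditions: toluene (5 mM), 2,6-di-tert-butyl-4-methylpyridine (0.2 equiv), 90 °C, sealed tube
Reagents that add atoms: none
Why: The electron-poor pyrone (diene C3–C6) and the electron-rich enol ether combine in an asynchronous inverse-electron-demand [4+2] cycloaddition, the bond from the nucleophilic enol β-carbon to pyrone C6 (C3a–C7a of the target) leading and the bond from the alkoxy carbon to pyrone C3 (C4–C5) following, with carbon dioxide retained at this temperature. The closest known reactions are the cycloadditions of electron-poor 2-pyrones with vinyl ethers that give isolable bridged lactones and the intramolecular Diels–Alder reactions of tethered 2-pyrones. The six-membered carbocycle closes by the cycloaddition itself, and the γ-lactone closes as the five-membered ring of a type 1 intramolecular Diels–Alder reaction with a three-atom ester tether (exo mode at the bond between the two tether-bearing carbons). Suprafacial addition fixes the two bridgeheads, and because the E geometry holds chain and alkoxy group cis, the known endo preference of the alkoxy group should put the chain endo and the tether exo, so that the lactone CH2 lies syn to the bridging oxygen (later CH2O cis to OH, the trans-fused lactone). The absolute configuration is set by the (S)-1-arylethyl group: in the s-trans enol ether with the carbinol C–H eclipsing the vinyl C–O bond the triisopropylphenyl ring shields one face and the pyrone should add to the other (Re face of the alkoxy-bearing carbon), any minor diastereomer being separable while the auxiliary is attached. The step needs regio-, endo/exo-, facial and periselectivity: the tether enforces a regiochemistry that also matches the polarity, the chain pyrone could reach the enol ether only by forming a four-membered ring, and the furan is mismatched with an electron-rich dienophile.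

Step 11
Reactants: 17 endo cycloadduct
Product: 18 7-endo-hydroxy cycloadduct (secondary alcohol at C7, syn to the C5=C6 bridge)
Conditions: TFA, CH2Cl2, 0 °C
Reagents that add atoms: none
Why: Acid-mediated SN1/E1 cleavage of the secondary benzylic ether should remove the auxiliary as its styrene and free the alcohol, which cannot reach either lactone carbonyl within the rigid cage.

Step 12
Reactants: 18 7-endo-hydroxy cycloadduct
Product: 19 bridged β-keto lactone (C7 ketone)
Conditions: Dess–Martin periodinane, CH2Cl2, 0 → 25 °C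
Reagents that add atoms: none
Why: Dess–Martin oxidation of the secondary alcohol should give the ketone, and since the carbon between ketone and lactone carbonyl is a bridgehead that cannot enolise, no epimerisation or elimination is expected.

Step 13
Reactants: 19 bridged β-keto lactone
Product: 22 (3aR,7aR)-3a-{2-[6-(furan-3-yl)-4-methyl-2-oxo-2H-pyran-3-yl]ethyl}-7a-hydroxy-3,3a,7,7a-tetrahydro-2-benzofuran-1,4-dione, via β-keto acid 20 (not isolated), via β,γ-enone 21 (not isolated)
Conditions: 1 M aq. HCl, THF, 45 °C
Reagents that add atoms: none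
Why: Acid-catalysed hydrolysis of the strained bridged β-keto lactone should free the tertiary alcohol and a β-keto acid that decarboxylates, and acid-catalysed tautomerisation of the resulting β,γ-enone into conjugation gives the enone without touching either stereocentre and without the base that would open a retro-aldol path.

Compound list
1 | (S)-1-(2,4,6-triisopropylphenyl)ethanol | C[C@H](O)c1c(C(C)C)cc(C(C)C)cc1C(C)C | starting material
2 | methyl propiolate | C#CC(=O)OC | starting material
3 | methyl (E)-3-[(1S)-1-(2,4,6-triisopropylphenyl)ethoxy]prop-2-enoate | C[C@H](O/C=C/C(=O)OC)c1c(C(C)C)cc(C(C)C)cc1C(C)C | intermediate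
4 | methyl 3-acetoxy-2-iodo-3-[(1S)-1-(2,4,6-triisopropylphenyl)ethoxy]propanoate (diastereomer mixture at C2 and C3, not isolated) | C[C@H](OC(OC(C)=O)C(I)C(=O)OC)c1c(C(C)C)cc(C(C)C)cc1C(C)C | intermediate
5 | methyl (Z)-2-iodo-3-[(1S)-1-(2,4,6-triisopropylphenyl)ethoxy]prop-2-enoate | C[C@H](O/C=C(\I)C(=O)OC)c1c(C(C)C)cc(C(C)C)cc1C(C)C | intermediate
6 | (Z)-2-iodo-3-[(1S)-1-(2,4,6-triisopropylphenyl)ethoxy]prop-2-en-1-ol | C[C@H](O/C=C(\I)CO)c1c(C(C)C)cc(C(C)C)cc1C(C)C | intermediate
7 | 3-acetyldihydrofuran-2(3H)-one (2-acetyl-γ-butyrolactone) | CC(=O)C1CCOC1=O | starting material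
8 | (Z)-1-(2-oxodihydrofuran-3(2H)-ylidene)ethyl trifluoromethanesulfonate (triflate cis to the lactone carbonyl) | C/C(OS(=O)(=O)C(F)(F)F)=C1\CCOC1=O | intermediate
9 | 3-ethynylfuran | C#Cc1ccoc1 | starting material
10 | (Z)-3-[4-(furan-3-yl)but-3-yn-2-ylidene]dihydrofuran-2(3H)-one (alkyne cis to the lactone carbonyl) | C/C(C#Cc1ccoc1)=C1\CCOC1=O | intermediate
11 | 6-(furan-3-yl)-3-(2-hydroxyethyl)-4-methyl-2H-pyran-2-one | Cc1cc(-c2ccoc2)oc(=O)c1CCO | intermediate
12 | 6-(furan-3-yl)-3-(2-iodoethyl)-4-methyl-2H-pyran-2-one | Cc1cc(-c2ccoc2)oc(=O)c1CCI | intermediate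
13 | {2-[6-(furan-3-yl)-4-methyl-2-oxo-2H-pyran-3-yl]ethyl}zinc iodide (not isolated) | Cc1cc(-c2ccoc2)oc(=O)c1CC[Zn]I | intermediate
14 | 6-(furan-3-yl)-3-{(3E)-3-(hydroxymethyl)-4-[(1S)-1-(2,4,6-triisopropylphenyl)ethoxy]but-3-en-1-yl}-4-methyl-2H-pyran-2-one (alkoxy cis to the chain) | C[C@H](O/C=C(\CCc1c(C)cc(-c2ccoc2)oc1=O)CO)c1c(C(C)C)cc(C(C)C)cc1C(C)C | intermediate
15 | 2-oxo-2H-pyran-6-carboxylic acid | O=C(O)c1cccc(=O)o1 | starting material
16 | (2E)-2-{2-[6-(furan-3-yl)-4-methyl-2-oxo-2H-pyran-3-yl]ethyl}-3-[(1S)-1-(2,4,6-triisopropylphenyl)ethoxy]prop-2-en-1-yl 2-oxo-2H-pyran-6-carboxylate | C[C@H](O/C=C(\CCc1c(C)cc(-c2ccoc2)oc1=O)COC(=O)c1cccc(=O)o1)c1c(C(C)C)cc(C(C)C)cc1C(C)C | intermediate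
17 | endo cycloadduct: 2-oxabicyclo[2.2.2]oct-5-en-3-one with a γ-lactone (C1–C(=O)–O–CH2–C8) fused across C1–C8, lactone CH2 syn to O2, pyronylethyl chain on C8 and (1S)-1-(2,4,6-triisopropylphenyl)ethoxy on C7 both syn to C5=C6, H at C4 | Cc1cc(-c2ccoc2)oc(=O)c1CC[C@@]12COC(=O)[C@]13OC(=O)[C@@H](C=C3)[C@H]2O[C@@H](C)c1c(C(C)C)cc(C(C)C)cc1C(C)C | intermediate
18 | 7-endo-hydroxy cycloadduct (as 17 with OH in place of the arylethoxy group) | Cc1cc(-c2ccoc2)oc(=O)c1CC[C@@]12COC(=O)[C@]13OC(=O)[C@@H](C=C3)[C@H]2O | intermediate
19 | bridged β-keto lactone (as 18 with C7 oxidised to the ketone) | Cc1cc(-c2ccoc2)oc(=O)c1CC[C@@]12COC(=O)[C@]13OC(=O)[C@@H](C=C3)C2=O | intermediate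
20 | β-keto acid: 7a-hydroxy-1,4-dioxo-1,3,3a,4,5,7a-hexahydro-2-benzofuran-5-carboxylic acid carrying the pyronylethyl chain at C3a, C6=C7 alkene (not isolated) | Cc1cc(-c2ccoc2)oc(=O)c1CC[C@@]12COC(=O)[C@@]1(O)C=C[C@H](C(=O)O)C2=O | intermediate
21 | β,γ-enone: the 3,3a,5,7a-tetrahydro isomer of 22 with the C6=C7 alkene (not isolated) | Cc1cc(-c2ccoc2)oc(=O)c1CC[C@@]12COC(=O)[C@@]1(O)C=CCC2=O | intermediate
22 | (3aR,7aR)-3a-{2-[6-(furan-3-yl)-4-methyl-2-oxo-2H-pyran-3-yl]ethyl}-7a-hydroxy-3,3a,7,7a-tetrahydro-2-benzofuran-1,4-dione | Cc1cc(-c2ccoc2)oc(=O)c1CC[C@@]12COC(=O)[C@@]1(O)CC=CC2=O | target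

Total step count: 13. Longest linear sequence: 10 steps (steps 4–13, from 7).

Steps most likely to fail

Step 10. The three-atom ester tether may impose its own endo preference and override the alkoxy-endo rule, giving the cis-fused series. Facial control by the auxiliary may be weak. The temperature needed may also bring loss of carbon dioxide from the adduct or ionisation of the alkoxy-activated allylic ester before cycloaddition.
Fallback: an untethered cycloaddition in which only the alkoxy-endo rule and the auxiliary decide the topicity. It sets out from 14, which is silylated (TBSCl, imidazole, CH2Cl2) to the tert-butyldimethylsilyl ether F1. In parallel 15 is converted by Fischer esterification (MeOH, catalytic H2SO4) into methyl 2-oxo-2H-pyran-6-carboxylate F2. F1 and F2 are combined in CH2Cl2 at 12 kbar and 25 °C in an intermolecular inverse-demand Diels–Alder reaction, with regiochemistry set by the same polarity, to give the bridged adduct F3 (methyl ester at bridgehead C1, silyloxymethyl on C8 syn to the bridging oxygen). HF·pyridine in THF removes the silyl group, and the freed hydroxymethyl closes onto the neighbouring methyl ester (PPTS if needed). The route is rejoined at 17.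

Step 13. Water may attack the γ-lactone or the chain pyrone instead of the bridged lactone. The tertiary allylic C–O bond may ionise, or the product may dehydrate under acid before decarboxylation is complete.
Fallback: neutral de-allylative decarboxylation instead of hydrolysis. It sets out from 19, which is opened by titanate-catalysed transesterification (Ti(OiPr)4 catalytic, allyl alcohol, 50 °C) to the allyl β-keto ester F4 with the tertiary hydroxyl free. Pd(PPh3)4 (zerovalent palladium, catalytic) with morpholine in THF at 0 °C removes the allyl group and the β-keto acid decarboxylates. Brief PPTS treatment completes the shift of the alkene into conjugation. The route is rejoined at 22.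

Step 6. The carbonyl oxygen may close in the 5-exo mode to an ylidene butenolide, or the alkyne may simply be hydrated without release of the hydroxyethyl arm.
Fallback: cyclisation through the carboxylate instead of the lactone carbonyl. It sets out from 10, which is saponified (LiOH, 1 equiv, THF/H2O, 0 °C) to the lithium (Z)-hydroxy-enynoate F5. After one equivalent of acetic acid, ZnBr2 (catalytic) in THF promotes the known 6-endo-dig lactonisation of (Z)-2-en-4-ynoic acids. The route is rejoined at 11.

Further compounds
F1 | step 10 | 3-{(3E)-3-[(tert-butyldimethylsilyloxy)methyl]-4-[(1S)-1-(2,4,6-triisopropylphenyl)ethoxy]but-3-en-1-yl}-6-(furan-3-yl)-4-methyl-2H-pyran-2-one | C[C@H](O/C=C(\CCc1c(C)cc(-c2ccoc2)oc1=O)CO[Si](C)(C)C(C)(C)C)c1c(C(C)C)cc(C(C)C)cc1C(C)C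
F2 | step 10 | methyl 2-oxo-2H-pyran-6-carboxylate | COC(=O)c1cccc(=O)o1
F3 | step 10 | untethered endo adduct: methyl 2-oxabicyclo[2.2.2]oct-5-en-3-one-1-carboxylate with silyloxymethyl (syn to O2) and pyronylethyl chain on C8 and the (1S)-1-(2,4,6-triisopropylphenyl)ethoxy group on C7 syn to C5=C6 | Cc1cc(-c2ccoc2)oc(=O)c1CC[C@@]1(CO[Si](C)(C)C(C)(C)C)[C@]2(C(=O)OC)OC(=O)[C@@H](C=C2)[C@H]1O[C@@H](C)c1c(C(C)C)cc(C(C)C)cc1C(C)C
F4 | step 13 | allyl ester of β-keto acid 20 | Cc1cc(-c2ccoc2)oc(=O)c1CC[C@@]12COC(=O)[C@@]1(O)C=C[C@H](C(=O)OCC=C)C2=O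
F5 | step 6 | lithium (2Z)-5-(furan-3-yl)-2-(2-hydroxyethyl)-3-methylpent-2-en-4-ynoate | [Li+].C/C(C#Cc1ccoc1)=C(\CCO)C(=O)[O-]
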